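The cyclohexane ring (elemane numbering: C10 quaternary, C9 methylene, C8 acyloxy carbon, C7, C6 free carbinol, C5) is cut at its two opposite bonds C5–C10 and C7–C8. Both flank the C6 oxygen: C6(=O)–C5–C10–C1=C2 is a Claisen retron and C6(=O)–C7–C8–OH an aldol retron. The key step exploits this 1,3-relation of the C6 and C8 oxygens and the vinyl-bearing quaternary C10: in one pot an acyclic allyl dienyl ether, joined through a temporary C2–O–C6 bond, undergoes a [3,3] shift (C5–C10, vinyl group, C6 ketone), and the released C8 aldehyde is attacked by C7 to close the ring.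

Key step: step 8

Remark: ring atoms keep the elemane numbers throughout (C5 carries the C4 side chain with the C3 methylene and the C15 oxygen, C7 the C11–C13 unit, C10 the methyl and the C1=C2 vinyl group); 14–16 are racemates (their SMILES give both enantiomers), 17 and later compounds are single enantiomers; 1, 5, 6, 8 and 19 are taken as catalogue chemicals.

Step 1
Reactants: 1 4,4-dimethoxybut-1-yne
Product: 3 5,5-dimethoxypent-2-yn-1-ol, via lithium acetylide 2 (not isolated)
Conditions: n-BuLi, THF, −78 °C; (CH2O)n, −78 °C → rt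
Reagents that add atoms: paraformaldehyde (as formaldehyde), C=O
Why: Deprotonation of the terminal alkyne and 1,2-addition of the acetylide to formaldehyde (alkynylation of an aldehyde) should give the propargylic alcohol, with no stereocentre formed.

Step 2
Reactants: 3 5,5-dimethoxypent-2-yn-1-ol
Product: 4 (2Z)-5,5-dimethoxy-3-methylpent-2-en-1-ol
Conditions: MeMgBr (4 equiv), Fe(acac)3 (15 mol%), THF, −20 → 0 °C; aq. NH4Cl
Reagents that add atoms: methylmagnesium bromide, C[Mg]Br
Why: Alkoxide-directed iron-catalysed syn-carbomagnesiation of a propargylic alcohol places methyl on the distal alkyne carbon and magnesium on the proximal one (five-membered chelate), so protonation should give the (Z)-alkene with CH2OH cis to the acetal-bearing chain.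

Step 3
Reactants: 5 2,3-dibromoprop-1-ene, 6 ethynylmagnesium bromide
Product: 7 2-bromopent-1-en-4-yne
Conditions: CuCl (5 mol%), THF, 0 → 45 °C
Reagents that add atoms: none
Why: Copper-catalysed allylic substitution of the allylic bromide by the alkynyl Grignard reagent should give the skipped enyne, the vinylic bromide being inert.

Step 4
Reactants: 7 2-bromopent-1-en-4-yne, 8 [(tert-butyldimethylsilyl)oxy]acetaldehyde
Product: 10 6-bromo-1-[(tert-butyldimethylsilyl)oxy]hept-6-en-3-yn-2-ol (racemic), via bromomagnesium acetylide 9 (not isolated)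
Conditions: EtMgBr, THF, 0 °C → rt; then 8, −20 °C → rt
Reagents that add atoms: none
Why: Grignard exchange at the terminal alkyne and 1,2-addition of the alkynylmagnesium to the aldehyde should give the propargylic alcohol, whose racemic carbinol centre is removed in step 5.

Step 5
Reactants: 10 6-bromo-1-[(tert-butyldimethylsilyl)oxy]hept-6-en-3-yn-2-ol
Product: 11 6-bromo-1-[(tert-butyldimethylsilyl)oxy]hept-6-en-3-yn-2-one
Conditions: MnO2 (activated), CH2Cl2, rt
Reagents that add atoms: none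
Why: MnO2 oxidation of an activated (propargylic) alcohol should give the ynone without touching the silyl ether or the vinyl bromide.

Step 6
Reactants: 4 (2Z)-5,5-dimethoxy-3-methylpent-2-en-1-ol, 11 6-bromo-1-[(tert-butyldimethylsilyl)oxy]hept-6-en-3-yn-2-one
Product: 12 (3E)-6-bromo-1-[(tert-butyldimethylsilyl)oxy]-4-{[(2Z)-5,5-dimethoxy-3-methylpent-2-en-1-yl]oxy}hepta-3,6-dien-2-one
Conditions: PBu3 (10 mol%), CH2Cl2, 0 °C → rt
Reagents that add atoms: none
Why: Phosphine-catalysed oxa-Michael addition of the primary allylic alcohol to the ynone should give the thermodynamically favoured (E)-β-alkoxy enone (alkoxy trans to the acyl group), which fixes the enol ether geometry used in step 8.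

Step 7
Reactants: 12 (3E)-6-bromo-1-[(tert-butyldimethylsilyl)oxy]-4-{[(2Z)-5,5-dimethoxy-3-methylpent-2-en-1-yl]oxy}hepta-3,6-dien-2-one
Product: 13 tert-butyl({(3E)-6-bromo-4-{[(2Z)-5,5-dimethoxy-3-methylpent-2-en-1-yl]oxy}-2-methylidenehepta-3,6-dien-1-yl}oxy)dimethylsilane
Conditions: Cp2Ti(μ-CH2)(μ-Cl)AlMe2 (Tebbe reagent), pyridine, THF/toluene, −40 → 0 °C; basic work-up
Reagents that add atoms: Tebbe reagent, C[Al-]1(C)C[Ti](C2C=CC=C2)(C2C=CC=C2)[Cl+]1
Why: Titanium-carbene (Tebbe) methylenation of the vinylogous ester carbonyl is non-basic, so the acidic doubly allylic CH2 and the (E)-enol ether geometry should survive while the C4=C3 methylene is installed.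

Step 8
Reactants: 13 tert-butyl({(3E)-6-bromo-4-{[(2Z)-5,5-dimethoxy-3-methylpent-2-en-1-yl]oxy}-2-methylidenehepta-3,6-dien-1-yl}oxy)dimethylsilane
Product: 16 rac-(2R,3S,5S,6R)-6-(1-bromoethenyl)-3-ethenyl-5-hydroxy-3-methyl-2-{3-[(tert-butyldimethylsilyl)oxy]prop-1-en-2-yl}cyclohexan-1-one, via Claisen ketone 14 (not isolated), via keto aldehyde 15 (not isolated)
Conditions: (a) iPr2NEt (0.2 equiv), MeOH/H2O 4:1, 70 °C; (b) evaporate, In(OTf)3 (5 mol%), acetone/H2O, rt; (c) pyrrolidine (0.3 equiv), AcOH (0.3 equiv), THF, 0 °C → rt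
Reagents that add atoms: water, O
Why: Heating 13 brings about a concerted Claisen [3,3] shift through the chair array C5=C6–O–C2–C1=C10 that makes the C5–C10 bond, the C1=C2 vinyl group and the C6 ketone of 14; hydrolysis of the acetal then frees the C8 aldehyde (15), and the pyrrolidine enamine formed on the less hindered C7 side adds to it in an intramolecular aldol reaction that makes the C7–C8 bond. The closest known reaction types are the Claisen rearrangement of allyl 1,3-dien-2-yl ethers and the amine-catalysed aldol cyclisation of keto aldehydes. The only ring closure is the aldol step, a 6-(enolendo)-exo-trig attack on the aldehyde. C5 and C10 are set together by the chair transition state, in which the (2Z)-allyl geometry puts C9 axial and the (E)-enol ether geometry puts C4 equatorial, so that the C5 side chain ends cis to the C10 methyl group; C8 is set in a chair-like aldol transition state with the C5 side chain equatorial and the C10 methyl axial, where the aldehyde oxygen avoids the syn-axial methyl and becomes the equatorial hydroxyl cis to the vinyl group, and C7 settles as the equatorial epimer by enamine–iminium equilibration. The step needs the [3,3] shift to stop before a second, Cope-type shift of the 3-acyl-1,5-diene 14 and needs C5 to keep its configuration: the protic medium accelerates the polar Claisen transition state so that 70 °C should suffice, C5–H is tertiary and shielded by the quaternary C10, and only attack from C7 can close a six-membered ring. No stereocentre is present in 13, so 16 should form as the racemate of one diastereomer.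

Step 9
Reactants: 16 rac-(2R,3S,5S,6R)-6-(1-bromoethenyl)-3-ethenyl-5-hydroxy-3-methyl-2-{3-[(tert-butyldimethylsilyl)oxy]prop-1-en-2-yl}cyclohexan-1-one
Product: 17 (2R,3S,5S,6R)-6-(1-bromoethenyl)-3-ethenyl-5-hydroxy-3-methyl-2-{3-[(tert-butyldimethylsilyl)oxy]prop-1-en-2-yl}cyclohexan-1-one
Conditions: Candida antarctica lipase B (immobilised), vinyl acetate, MTBE, 30 °C, to about half conversion
Reagents that add atoms: none
Why: Lipase-catalysed kinetic resolution by transesterification should acetylate the (8R)-alcohol (the enantiomer that fits the empirical size rule for secondary alcohols, C7 being the larger neighbour) and leave the (8S)-ketol 17 untouched.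

Step 10
Reactants: 17 (2R,3S,5S,6R)-6-(1-bromoethenyl)-3-ethenyl-5-hydroxy-3-methyl-2-{3-[(tert-butyldimethylsilyl)oxy]prop-1-en-2-yl}cyclohexan-1-one
Product: 18 (1S,2R,3S,4R,5S)-2-(1-bromoethenyl)-5-ethenyl-5-methyl-4-{3-[(tert-butyldimethylsilyl)oxy]prop-1-en-2-yl}cyclohexane-1,3-diol
Conditions: Me4NBH(OAc)3, MeCN/AcOH 1:1, −30 °C
Reagents that add atoms: none
Why: Evans–Saksena reduction delivers hydride intramolecularly from the C8-bound acyloxyborohydride to the lower face of C6, which is also the face not blocked by the axial C10 methyl, so the axial C6 alcohol (1,3-anti diol) should result.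

Step 11
Reactants: 19 methyl (2R)-3-hydroxy-2-methylpropanoate
Product: 20 methyl (2R)-3-[(tert-butyldimethylsilyl)oxy]-2-methylpropanoate
Conditions: TBSCl, imidazole, DMF, rt
Reagents that add atoms: tert-butyldimethylsilyl chloride, CC(C)(C)[Si](C)(C)Cl
Why: Silylation of the primary alcohol protects it for the esterification, the stereocentre being untouched.

Step 12
Reactants: 20 methyl (2R)-3-[(tert-butyldimethylsilyl)oxy]-2-methylpropanoate
Product: 21 (2R)-3-[(tert-butyldimethylsilyl)oxy]-2-methylpropanoic acid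
Conditions: LiOH, THF/H2O, 0 °C → rt; then aq. HCl to pH 4
Reagents that add atoms: lithium hydroxide, [Li+].[OH-]
Why: Mild saponification of the methyl ester at low temperature should give the acid without epimerising the α-centre or cleaving the primary silyl ether.

Step 13
Reactants: 18 (1S,2R,3S,4R,5S)-2-(1-bromoethenyl)-5-ethenyl-5-methyl-4-{3-[(tert-butyldimethylsilyl)oxy]prop-1-en-2-yl}cyclohexane-1,3-diol, 21 (2R)-3-[(tert-butyldimethylsilyl)oxy]-2-methylpropanoic acid
Product: 22 (1S,2S,3S,4R,5S)-2-(1-bromoethenyl)-5-ethenyl-3-hydroxy-5-methyl-4-{3-[(tert-butyldimethylsilyl)oxy]prop-1-en-2-yl}cyclohexyl (2R)-3-[(tert-butyldimethylsilyl)oxy]-2-methylpropanoate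
Conditions: DCC, DMAP (0.1 equiv), CH2Cl2, 0 °C → rt
Reagents that add atoms: none
Why: Steglich esterification should acylate the equatorial C8 hydroxyl selectively, because the axial C6 hydroxyl lies between two branched carbons and syn-axial to the C10 methyl group.

Step 14
Reactants: 22 (1S,2S,3S,4R,5S)-2-(1-bromoethenyl)-5-ethenyl-3-hydroxy-5-methyl-4-{3-[(tert-butyldimethylsilyl)oxy]prop-1-en-2-yl}cyclohexyl (2R)-3-[(tert-butyldimethylsilyl)oxy]-2-methylpropanoate
Product: 23 (1S,2R,3S,4R,5S)-2-(1-bromoethenyl)-5-ethenyl-5-methyl-4-{3-[(tert-butyldimethylsilyl)oxy]prop-1-en-2-yl}-3-[(triethylsilyl)oxy]cyclohexyl (2R)-3-[(tert-butyldimethylsilyl)oxy]-2-methylpropanoate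
Conditions: TESOTf, 2,6-lutidine, CH2Cl2, −78 → 0 °C
Reagents that add atoms: triethylsilyl trifluoromethanesulfonate, CC[Si](CC)(CC)OS(=O)(=O)C(F)(F)F
Why: Silylation with the reactive silyl triflate should cap the hindered C6 hydroxyl so that it cannot trap the acyl–palladium of step 15 as a lactone.

Step 15
Reactants: 23 (1S,2R,3S,4R,5S)-2-(1-bromoethenyl)-5-ethenyl-5-methyl-4-{3-[(tert-butyldimethylsilyl)oxy]prop-1-en-2-yl}-3-[(triethylsilyl)oxy]cyclohexyl (2R)-3-[(tert-butyldimethylsilyl)oxy]-2-methylpropanoate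
Product: 24 (1S,2R,3S,4R,5S)-5-ethenyl-5-methyl-4-{3-[(tert-butyldimethylsilyl)oxy]prop-1-en-2-yl}-2-{3-oxo-3-[2-(trimethylsilyl)ethoxy]prop-1-en-2-yl}-3-[(triethylsilyl)oxy]cyclohexyl (2R)-3-[(tert-butyldimethylsilyl)oxy]-2-methylpropanoate
Conditions: Pd(PPh3)4 (5 mol%), CO (3 atm), Me3SiCH2CH2OH (5 equiv), Et3N, DMF, 60 °C
Reagents that add atoms: carbon monoxide, [C-]#[O+]; 2-(trimethylsilyl)ethanol, C[Si](C)(C)CCO
Why: Palladium-catalysed alkoxycarbonylation of the vinyl bromide (oxidative addition, CO insertion, alcoholysis of the acyl–palladium) should turn the 1-bromoethenyl group into the acrylate ester with the alkene position kept.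

Step 16
Reactants: 24 (1S,2R,3S,4R,5S)-5-ethenyl-5-methyl-4-{3-[(tert-butyldimethylsilyl)oxy]prop-1-en-2-yl}-2-{3-oxo-3-[2-(trimethylsilyl)ethoxy]prop-1-en-2-yl}-3-[(triethylsilyl)oxy]cyclohexyl (2R)-3-[(tert-butyldimethylsilyl)oxy]-2-methylpropanoate
Product: 25 (1S,2S,3S,4R,5S)-2-(1-carboxyethenyl)-5-ethenyl-3-hydroxy-4-(3-hydroxyprop-1-en-2-yl)-5-methylcyclohexyl (2R)-3-hydroxy-2-methylpropanoate (CNP0462645.4)
Conditions: TBAF/AcOH 1:1 (excess), THF, 0 °C → rt; work-up at pH 5
Reagents that add atoms: none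
Why: Buffered fluoride should cleave the three silyl ethers and fragment the 2-(trimethylsilyl)ethyl ester in one operation, and the near-neutral medium should avoid acyl migration and lactonisation of the acid onto the C6 hydroxyl.

Compound list
1 | 4,4-dimethoxybut-1-yne | C#CCC(OC)OC | starting material
2 | lithium 4,4-dimethoxybut-1-yn-1-ide (not isolated) | [Li]C#CCC(OC)OC | intermediate
3 | 5,5-dimethoxypent-2-yn-1-ol | OCC#CCC(OC)OC | intermediate
4 | (2Z)-5,5-dimethoxy-3-methylpent-2-en-1-ol | OC/C=C(/C)CC(OC)OC | intermediate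
5 | 2,3-dibromoprop-1-ene | C=C(Br)CBr | starting material
6 | ethynylmagnesium bromide | C#C[Mg]Br | starting material
7 | 2-bromopent-1-en-4-yne | C=C(Br)CC#C | intermediate
8 | [(tert-butyldimethylsilyl)oxy]acetaldehyde | CC(C)(C)[Si](C)(C)OCC=O | starting material
9 | (4-bromopent-4-en-1-yn-1-yl)magnesium bromide (not isolated) | C=C(Br)CC#C[Mg]Br | intermediate
10 | 6-bromo-1-[(tert-butyldimethylsilyl)oxy]hept-6-en-3-yn-2-ol (racemic) | CC(C)(C)[Si](C)(C)OCC(O)C#CCC(Br)=C | intermediate
11 | 6-bromo-1-[(tert-butyldimethylsilyl)oxy]hept-6-en-3-yn-2-one | CC(C)(C)[Si](C)(C)OCC(=O)C#CCC(Br)=C | intermediate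
12 | (3E)-6-bromo-1-[(tert-butyldimethylsilyl)oxy]-4-{[(2Z)-5,5-dimethoxy-3-methylpent-2-en-1-yl]oxy}hepta-3,6-dien-2-one | CC(C)(C)[Si](C)(C)OCC(=O)/C=C(\CC(Br)=C)OC/C=C(/C)CC(OC)OC | intermediate
13 | tert-butyl({(3E)-6-bromo-4-{[(2Z)-5,5-dimethoxy-3-methylpent-2-en-1-yl]oxy}-2-methylidenehepta-3,6-dien-1-yl}oxy)dimethylsilane | CC(C)(C)[Si](C)(C)OCC(=C)/C=C(\CC(Br)=C)OC/C=C(/C)CC(OC)OC | intermediate
14 | rac-(5R,6S)-2-bromo-6-ethenyl-8,8-dimethoxy-6-methyl-5-{3-[(tert-butyldimethylsilyl)oxy]prop-1-en-2-yl}oct-1-en-4-one (not isolated) | C=C[C@](C)(CC(OC)OC)[C@@H](C(=O)CC(Br)=C)C(=C)CO[Si](C)(C)C(C)(C)C.C=C[C@@](C)(CC(OC)OC)[C@H](C(=O)CC(Br)=C)C(=C)CO[Si](C)(C)C(C)(C)C | intermediate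
15 | rac-(3S,4R)-7-bromo-3-ethenyl-3-methyl-5-oxo-4-{3-[(tert-butyldimethylsilyl)oxy]prop-1-en-2-yl}oct-7-enal (not isolated) | C=C[C@](C)(CC=O)[C@@H](C(=O)CC(Br)=C)C(=C)CO[Si](C)(C)C(C)(C)C.C=C[C@@](C)(CC=O)[C@H](C(=O)CC(Br)=C)C(=C)CO[Si](C)(C)C(C)(C)C | intermediate
16 | rac-(2R,3S,5S,6R)-6-(1-bromoethenyl)-3-ethenyl-5-hydroxy-3-methyl-2-{3-[(tert-butyldimethylsilyl)oxy]prop-1-en-2-yl}cyclohexan-1-one | C=C[C@]1(C)C[C@H](O)[C@@H](C(Br)=C)C(=O)[C@H]1C(=C)CO[Si](C)(C)C(C)(C)C.C=C[C@@]1(C)C[C@@H](O)[C@H](C(Br)=C)C(=O)[C@@H]1C(=C)CO[Si](C)(C)C(C)(C)C | intermediate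
17 | (2R,3S,5S,6R)-6-(1-bromoethenyl)-3-ethenyl-5-hydroxy-3-methyl-2-{3-[(tert-butyldimethylsilyl)oxy]prop-1-en-2-yl}cyclohexan-1-one | C=C[C@]1(C)C[C@H](O)[C@@H](C(Br)=C)C(=O)[C@H]1C(=C)CO[Si](C)(C)C(C)(C)C | intermediate
18 | (1S,2R,3S,4R,5S)-2-(1-bromoethenyl)-5-ethenyl-5-methyl-4-{3-[(tert-butyldimethylsilyl)oxy]prop-1-en-2-yl}cyclohexane-1,3-diol | C=C[C@]1(C)C[C@H](O)[C@@H](C(Br)=C)[C@@H](O)[C@H]1C(=C)CO[Si](C)(C)C(C)(C)C | intermediate
19 | methyl (2R)-3-hydroxy-2-methylpropanoate | COC(=O)[C@H](C)CO | starting material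
20 | methyl (2R)-3-[(tert-butyldimethylsilyl)oxy]-2-methylpropanoate | COC(=O)[C@H](C)CO[Si](C)(C)C(C)(C)C | intermediate
21 | (2R)-3-[(tert-butyldimethylsilyl)oxy]-2-methylpropanoic acid | OC(=O)[C@H](C)CO[Si](C)(C)C(C)(C)C | intermediate
22 | (1S,2S,3S,4R,5S)-2-(1-bromoethenyl)-5-ethenyl-3-hydroxy-5-methyl-4-{3-[(tert-butyldimethylsilyl)oxy]prop-1-en-2-yl}cyclohexyl (2R)-3-[(tert-butyldimethylsilyl)oxy]-2-methylpropanoate | C=C[C@]1(C)C[C@H](OC(=O)[C@H](C)CO[Si](C)(C)C(C)(C)C)[C@@H](C(Br)=C)[C@@H](O)[C@H]1C(=C)CO[Si](C)(C)C(C)(C)C | intermediate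
23 | (1S,2R,3S,4R,5S)-2-(1-bromoethenyl)-5-ethenyl-5-methyl-4-{3-[(tert-butyldimethylsilyl)oxy]prop-1-en-2-yl}-3-[(triethylsilyl)oxy]cyclohexyl (2R)-3-[(tert-butyldimethylsilyl)oxy]-2-methylpropanoate | C=C[C@]1(C)C[C@H](OC(=O)[C@H](C)CO[Si](C)(C)C(C)(C)C)[C@@H](C(Br)=C)[C@@H](O[Si](CC)(CC)CC)[C@H]1C(=C)CO[Si](C)(C)C(C)(C)C | intermediate
24 | (1S,2R,3S,4R,5S)-5-ethenyl-5-methyl-4-{3-[(tert-butyldimethylsilyl)oxy]prop-1-en-2-yl}-2-{3-oxo-3-[2-(trimethylsilyl)ethoxy]prop-1-en-2-yl}-3-[(triethylsilyl)oxy]cyclohexyl (2R)-3-[(tert-butyldimethylsilyl)oxy]-2-methylpropanoate | C=C[C@]1(C)C[C@H](OC(=O)[C@H](C)CO[Si](C)(C)C(C)(C)C)[C@@H](C(=C)C(=O)OCC[Si](C)(C)C)[C@@H](O[Si](CC)(CC)CC)[C@H]1C(=C)CO[Si](C)(C)C(C)(C)C | intermediate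
25 | (1S,2S,3S,4R,5S)-2-(1-carboxyethenyl)-5-ethenyl-3-hydroxy-4-(3-hydroxyprop-1-en-2-yl)-5-methylcyclohexyl (2R)-3-hydroxy-2-methylpropanoate (CNP0462645.4) | C=C[C@]1(C)C[C@H](OC(=O)[C@H](C)CO)[C@@H](C(=C)C(=O)O)[C@@H](O)[C@H]1C(=C)CO | target

Total step count: 16.
Longest linear sequence: 12 steps (steps 3, 4, 5, 6, 7, 8, 9, 10, 13, 14, 15, 16).

Steps most likely to fail

Step 8. The acyclic ketone 14 is a 3-acyl-1,5-diene, so a second [3,3] (Cope-type) shift to a linear conjugated enone may follow the first shift at the same temperature and erase the C5–C10 bond; enolisation towards C5 before ring closure would also lose the relay of configuration from C5 to C8. The fallback sets out from 13 and comes back at 16. The rearrangement is run with iBu3Al in CH2Cl2 at −20 °C to rt as a Claisen rearrangement with reduction in the flask, so that the ketone is trapped at once as the homoallylic alcohol F1, which lacks the acyl group that activates the Cope shift. Oxidation of F1 with Dess–Martin periodinane at 0 °C gives 14 as an isolated compound. Acetal cleavage (In(OTf)3, wet acetone) and the pyrrolidine/AcOH aldol closure are then run as a separate cold operation to reach 16.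

Step 9. The lipase may discriminate poorly between the enantiomers because both carbons next to C8 are bulky, or it may acylate this hindered alcohol too slowly. The fallback sets out from 16 and comes back at 22. Racemic 16 is reduced with Me4NBH(OAc)3 to the racemic diol F2, which is esterified with acid 21 (DCC, DMAP) to give 22 together with the diastereomeric ester F3. The two diastereomers are separated by chromatography, a classical resolution that uses the acyl group the target needs anyway, and 22 goes on to step 14.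

Step 15. Oxidative addition at the hindered 1,1-disubstituted vinyl bromide may be slow, and the alkenyl–palladium may insert into a neighbouring alkene (intramolecular Heck reaction) before it takes up CO. The fallback sets out from 23 and comes back at 25. A nickel-catalysed reductive carboxylation with CO2 (NiCl2(PPh3)2, Mn powder, Et4NI, DMF, CO2 1 atm, rt) gives the free acrylic acid F4 directly. Global desilylation of F4 with HF·pyridine (THF/pyridine, 0 °C) then gives 25.

Further compounds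
F1 | step 8 | rac-(5R,6S)-2-bromo-6-ethenyl-8,8-dimethoxy-6-methyl-5-{3-[(tert-butyldimethylsilyl)oxy]prop-1-en-2-yl}oct-1-en-4-ol (both C4 epimers) | C=C[C@](C)(CC(OC)OC)[C@@H](C(O)CC(Br)=C)C(=C)CO[Si](C)(C)C(C)(C)C.C=C[C@@](C)(CC(OC)OC)[C@H](C(O)CC(Br)=C)C(=C)CO[Si](C)(C)C(C)(C)C
F2 | step 9 | rac-(1S,2R,3S,4R,5S)-2-(1-bromoethenyl)-5-ethenyl-5-methyl-4-{3-[(tert-butyldimethylsilyl)oxy]prop-1-en-2-yl}cyclohexane-1,3-diol | C=C[C@]1(C)C[C@H](O)[C@@H](C(Br)=C)[C@@H](O)[C@H]1C(=C)CO[Si](C)(C)C(C)(C)C.C=C[C@@]1(C)C[C@@H](O)[C@H](C(Br)=C)[C@H](O)[C@@H]1C(=C)CO[Si](C)(C)C(C)(C)C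
F3 | step 9 | (1R,2R,3R,4S,5R)-2-(1-bromoethenyl)-5-ethenyl-3-hydroxy-5-methyl-4-{3-[(tert-butyldimethylsilyl)oxy]prop-1-en-2-yl}cyclohexyl (2R)-3-[(tert-butyldimethylsilyl)oxy]-2-methylpropanoate | C=C[C@@]1(C)C[C@@H](OC(=O)[C@H](C)CO[Si](C)(C)C(C)(C)C)[C@H](C(Br)=C)[C@H](O)[C@@H]1C(=C)CO[Si](C)(C)C(C)(C)C
F4 | step 15 | (1S,2R,3S,4R,5S)-2-(1-carboxyethenyl)-5-ethenyl-5-methyl-4-{3-[(tert-butyldimethylsilyl)oxy]prop-1-en-2-yl}-3-[(triethylsilyl)oxy]cyclohexyl (2R)-3-[(tert-butyldimethylsilyl)oxy]-2-methylpropanoate | C=C[C@]1(C)C[C@H](OC(=O)[C@H](C)CO[Si](C)(C)C(C)(C)C)[C@@H](C(=C)C(=O)O)[C@@H](O[Si](CC)(CC)CC)[C@H]1C(=C)CO[Si](C)(C)C(C)(C)C
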